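The quinone ring (C1–C4) is 1,4-dioxygenated, bears its single carbon substituent, the stereogenic carbinol C1′, at C2, and is fused to the hydroquinone ring (C4a–C8a). This pattern is the signature of a chromium carbene benzannulation, so the ring is cut into an aryl(methoxy)carbene carbon (C4), a terminal alkyne (C3–H and C2, with C1′ already S-configured) and one CO ligand (C1). A single operation forms C4–C3, C2–C1 and C1–C8a; oxidative work-up with (NH4)2Ce(NO3)6 then gives the naphthoquinone. The precursors are a pentacarbonylchromium carbene made from bis-MOM hydroquinone and an enantioenriched O-silyl propargylic enyne. Alkannin is unmasked and the tiglate attached last.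

Key step: step 8

Remark: naphthazarins interconvert rapidly between ring tautomers, so alkannin and its silyl ether are drawn with the side chain on the quinone ring; η6-arene chromium complexes are written in SMILES as the arene plus a Cr(CO)3 fragment.

Step 1
Reactants: 1 hydroquinone
Product: 2 1,4-bis(methoxymethoxy)benzene
Conditions: MOMCl (2.5 equiv), i-Pr2NEt (3 equiv), CH2Cl2/THF, 0 °C to rt
Reagents that add atoms: chloromethyl methyl ether, COCCl
Why: Double O-alkylation of the phenols with the α-chloro ether under amine base (Williamson-type acetal formation) is fast and installs groups that later direct ortho-lithiation and leave without strong acid.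

Step 2
Reactants: 2 1,4-bis(methoxymethoxy)benzene; 3 chromium hexacarbonyl
Product: 6 pentacarbonyl{[2,5-bis(methoxymethoxy)phenyl](methoxy)carbene}chromium, via aryllithium 4 (not isolated), via lithium acylchromate 5 (not isolated)
Conditions: n-BuLi, TMEDA, THF, 0 °C; Cr(CO)6, THF, 0 °C to rt; solvent switch, then MeOTf, CH2Cl2, 0 °C
Reagents that add atoms: methyl trifluoromethanesulfonate, COS(=O)(=O)C(F)(F)F
Why: Directed ortho-metalation beside a MOM ether (all four ring hydrogens are equivalent) followed by the Fischer carbene synthesis, in which the aryllithium adds to a CO ligand and the acylchromate is O-methylated, is the standard entry to aryl(methoxy)carbene complexes.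

Step 3
Reactants: 7 4-methylpent-3-enoic acid
Product: 9 N-methoxy-N,4-dimethylpent-3-enamide, via acyl imidazolide 8 (not isolated)
Conditions: CDI, CH2Cl2, rt; then MeNH(OMe)·HCl, rt
Reagents that add atoms: N,O-dimethylhydroxylamine hydrochloride, CNOC.Cl
Why: Weinreb amide formation through the acyl imidazolide runs without strong acid or base, so the β,γ-alkene should not move into conjugation.

Step 4
Reactants: 9 N-methoxy-N,4-dimethylpent-3-enamide; 10 trimethylsilylacetylene
Product: 13 6-methyl-1-(trimethylsilyl)hept-5-en-1-yn-3-one, via lithium silylacetylide 11 (not isolated), via tetrahedral lithium adduct 12 (not isolated)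
Conditions: 10, n-BuLi, THF, −78 °C; then 9, −78 to 0 °C; cold aq NH4Cl
Reagents that add atoms: none
Why: Weinreb ketone synthesis: the acetylide adds once because the chelated tetrahedral adduct survives until the cold buffered quench, which releases the ynone with the alkene still out of conjugation.

Step 5
Reactants: 13 6-methyl-1-(trimethylsilyl)hept-5-en-1-yn-3-one
Product: 14 (S)-6-methyl-1-(trimethylsilyl)hept-5-en-1-yn-3-ol
Conditions: Ru[(S,S)-TsNCH(Ph)CH(Ph)NH](η6-p-cymene) (2 mol %, preformed, no added base), i-PrOH, rt
Reagents that add atoms: none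
Why: Noyori asymmetric transfer hydrogenation of an alkynyl ketone, in which the alkyne acts as the π-substituent so that the (S,S)-configured catalyst should deliver hydride to the face giving the S carbinol, and the base-free amido complex avoids enolisation of the doubly activated CH2 group.

Step 6
Reactants: 14 (S)-6-methyl-1-(trimethylsilyl)hept-5-en-1-yn-3-ol
Product: 15 (S)-3-(tert-butyldimethylsilyloxy)-6-methyl-1-(trimethylsilyl)hept-5-en-1-yne
Conditions: TBSCl, imidazole, DMF, rt
Reagents that add atoms: tert-butyldimethylsilyl chloride, CC(C)(C)[Si](C)(C)Cl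
Why: Imidazole-promoted silylation of a secondary alcohol is routine and does not touch the stereocentre, and the bulky silyl ether is the inert, non-ionising propargylic group wanted for the benzannulation.

Step 7
Reactants: 15 (S)-3-(tert-butyldimethylsilyloxy)-6-methyl-1-(trimethylsilyl)hept-5-en-1-yne
Product: 16 (S)-3-(tert-butyldimethylsilyloxy)-6-methylhept-5-en-1-yne
Conditions: K2CO3 (0.2 equiv), MeOH, rt
Reagents that add atoms: none
Why: Methoxide-mediated protodesilylation cleaves only the alkynyl C–Si bond, since a secondary O-TBS ether is stable to K2CO3 in MeOH.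

Step 8
Reactants: 6 pentacarbonyl{[2,5-bis(methoxymethoxy)phenyl](methoxy)carbene}chromium; 16 (S)-3-(tert-butyldimethylsilyloxy)-6-methylhept-5-en-1-yne
Product: 19 2-[(S)-1-(tert-butyldimethylsilyloxy)-4-methylpent-3-enyl]-5,8-bis(methoxymethoxy)naphthalene-1,4-dione, via chromium-bound naphthol 17 (not isolated), via free naphthol 18 (not isolated)
Conditions: 6 (1.3 equiv), THF, 55 °C, argon, dark; then (NH4)2Ce(NO3)6, MeCN/H2O, 0 °C
Reagents that add atoms: water, O
Why: Dötz benzannulation followed by oxidative demetalation and oxidative demethylation: loss of one CO (helped by chelation of the ortho acetal oxygen) lets the alkyne insert so that its unsubstituted carbon bonds to the carbene carbon and the carbon carrying the bulky silyloxyalkyl group sits on chromium, CO insertion gives a chromium-bound vinylketene, and ring closure with tautomerisation gives the Cr(CO)3-bound 4-methoxy-1-naphthol, which tetravalent cerium strips of chromium and oxidises, water attacking C4 with loss of methanol. The closest known reaction type is the benzannulation of aryl(alkoxy)chromium carbenes with terminal propargylic ethers with cerium work-up to naphthoquinones. The one ring formed (C1–C4 with C4a and C8a) closes by thermal 6π-electrocyclisation of the dienylketene onto the only free ortho carbon of the aryl group. No stereocentre is created, and C1′ is not a reacting atom, so its S configuration is carried through. The step needs phenol formation to beat cyclobutenone, indene and furan formation and alkene cyclopropanation, which the aryl methoxy carbene in THF and the short tether to the trisubstituted alkene should secure. The insertion regiochemistry is fixed by the terminal alkyne and is in any case erased in the quinone, and oxidation should stop at the mono-quinone because the acetal-bearing ring is then deactivated.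

Step 9
Reactants: 19 2-[(S)-1-(tert-butyldimethylsilyloxy)-4-methylpent-3-enyl]-5,8-bis(methoxymethoxy)naphthalene-1,4-dione
Product: 21 2-[(S)-1-(tert-butyldimethylsilyloxy)-4-methylpent-3-enyl]-5,8-dihydroxynaphthalene-1,4-dione, via bis-TMS aryl ether 20 (not isolated)
Conditions: TMSOTf (4 equiv), 2,2′-bipyridyl (6 equiv), MeCN, 0 °C to rt; then H2O
Reagents that add atoms: none
Why: Silyl triflate–2,2′-bipyridyl cleavage of aromatic MOM ethers transfers the methoxymethyl groups to the pyridine base and holds the phenols as TMS ethers until the aqueous quench, so no Brønsted acid is present, the side chain stays on a fixed electron-poor quinone ring, and the alkyl TBS ether and the alkene should be left alone.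

Step 10
Reactants: 21 2-[(S)-1-(tert-butyldimethylsilyloxy)-4-methylpent-3-enyl]-5,8-dihydroxynaphthalene-1,4-dione
Product: 22 alkannin, 5,8-dihydroxy-2-[(S)-1-hydroxy-4-methylpent-3-enyl]naphthalene-1,4-dione
Conditions: HF·pyridine, pyridine, THF, 0 °C to rt, dark
Reagents that add atoms: none
Why: Fluoride-mediated desilylation with buffered HF·pyridine removes the secondary TBS ether without the base that degrades naphthazarins and without acid strong enough to ionise C1′ or to add the alcohol across the alkene.

Step 11
Reactants: 22 alkannin; 23 tiglic acid, (E)-2-methylbut-2-enoic acid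
Product: 25 alkannin tiglate, (S)-1-(5,8-dihydroxy-1,4-dioxo-1,4-dihydronaphthalen-2-yl)-4-methylpent-3-enyl (E)-2-methylbut-2-enoate, via O-acylisourea 24 (not isolated)
Conditions: DCC, DMAP (cat.), CH2Cl2, 0 °C to rt, dark
Reagents that add atoms: none
Why: Steglich esterification should acylate only the aliphatic secondary alcohol because the two peri phenols are tied up in hydrogen bonds to the quinone carbonyls, and the E geometry is that of the tiglic acid used.

Compound list
1 | hydroquinone | Oc1ccc(O)cc1 | starting material
2 | 1,4-bis(methoxymethoxy)benzene | COCOc1ccc(OCOC)cc1 | intermediate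
3 | chromium hexacarbonyl | O=C=[Cr](=C=O)(=C=O)(=C=O)(=C=O)=C=O | starting material
4 | [2,5-bis(methoxymethoxy)phenyl]lithium | [Li]c1cc(OCOC)ccc1OCOC | intermediate (not isolated)
5 | lithium pentacarbonyl[2,5-bis(methoxymethoxy)benzoyl]chromate | [Li+].[O-]C(c1cc(OCOC)ccc1OCOC)=[Cr](=C=O)(=C=O)(=C=O)(=C=O)=C=O | intermediate (not isolated)
6 | pentacarbonyl{[2,5-bis(methoxymethoxy)phenyl](methoxy)carbene}chromium | COC(c1cc(OCOC)ccc1OCOC)=[Cr](=C=O)(=C=O)(=C=O)(=C=O)=C=O | intermediate
7 | 4-methylpent-3-enoic acid | CC(C)=CCC(=O)O | starting material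
8 | 1-(4-methylpent-3-enoyl)imidazole | CC(C)=CCC(=O)n1ccnc1 | intermediate (not isolated)
9 | N-methoxy-N,4-dimethylpent-3-enamide | CC(C)=CCC(=O)N(C)OC | intermediate
10 | trimethylsilylacetylene | C#C[Si](C)(C)C | starting material
11 | lithium (trimethylsilyl)acetylide | [Li]C#C[Si](C)(C)C | intermediate (not isolated)
12 | lithium 3-[methoxy(methyl)amino]-6-methyl-1-(trimethylsilyl)hept-5-en-1-yn-3-olate | CC(C)=CCC(O[Li])(N(C)OC)C#C[Si](C)(C)C | intermediate (not isolated)
13 | 6-methyl-1-(trimethylsilyl)hept-5-en-1-yn-3-one | CC(C)=CCC(=O)C#C[Si](C)(C)C | intermediate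
14 | (S)-6-methyl-1-(trimethylsilyl)hept-5-en-1-yn-3-ol | O[C@@H](CC=C(C)C)C#C[Si](C)(C)C | intermediate
15 | (S)-3-(tert-butyldimethylsilyloxy)-6-methyl-1-(trimethylsilyl)hept-5-en-1-yne | CC(C)(C)[Si](C)(C)O[C@@H](CC=C(C)C)C#C[Si](C)(C)C | intermediate
16 | (S)-3-(tert-butyldimethylsilyloxy)-6-methylhept-5-en-1-yne | CC(C)(C)[Si](C)(C)O[C@@H](CC=C(C)C)C#C | intermediate
17 | tricarbonyl{η6-2-[(S)-1-(tert-butyldimethylsilyloxy)-4-methylpent-3-enyl]-4-methoxy-5,8-bis(methoxymethoxy)naphthalen-1-ol}chromium | CC(C)(C)[Si](C)(C)O[C@@H](CC=C(C)C)c1cc(OC)c2c(OCOC)ccc(OCOC)c2c1O.O=C=[Cr](=C=O)=C=O | intermediate (not isolated)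
18 | 2-[(S)-1-(tert-butyldimethylsilyloxy)-4-methylpent-3-enyl]-4-methoxy-5,8-bis(methoxymethoxy)naphthalen-1-ol | CC(C)(C)[Si](C)(C)O[C@@H](CC=C(C)C)c1cc(OC)c2c(OCOC)ccc(OCOC)c2c1O | intermediate (not isolated)
19 | 2-[(S)-1-(tert-butyldimethylsilyloxy)-4-methylpent-3-enyl]-5,8-bis(methoxymethoxy)naphthalene-1,4-dione | CC(C)(C)[Si](C)(C)O[C@@H](CC=C(C)C)C1=CC(=O)c2c(OCOC)ccc(OCOC)c2C1=O | intermediate
20 | 2-[(S)-1-(tert-butyldimethylsilyloxy)-4-methylpent-3-enyl]-5,8-bis(trimethylsilyloxy)naphthalene-1,4-dione | CC(C)(C)[Si](C)(C)O[C@@H](CC=C(C)C)C1=CC(=O)c2c(O[Si](C)(C)C)ccc(O[Si](C)(C)C)c2C1=O | intermediate (not isolated)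
21 | 2-[(S)-1-(tert-butyldimethylsilyloxy)-4-methylpent-3-enyl]-5,8-dihydroxynaphthalene-1,4-dione | CC(C)(C)[Si](C)(C)O[C@@H](CC=C(C)C)C1=CC(=O)c2c(O)ccc(O)c2C1=O | intermediate
22 | alkannin | O[C@@H](CC=C(C)C)C1=CC(=O)c2c(O)ccc(O)c2C1=O | intermediate
23 | tiglic acid | C/C=C(\C)C(=O)O | starting material
24 | N,N′-dicyclohexyl-O-[(E)-2-methylbut-2-enoyl]isourea | C/C=C(\C)C(=O)OC(=NC1CCCCC1)NC1CCCCC1 | intermediate (not isolated)
25 | alkannin tiglate | C/C=C(\C)C(=O)O[C@@H](CC=C(C)C)C1=CC(=O)c2c(O)ccc(O)c2C1=O | target

Total step count: 11. Longest linear sequence: 9 steps (from acid 7 through steps 3 to 11).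

Steps most likely to fail

Step 8. The vinylcarbene or vinylketene may be diverted to non-phenol products, the alkyne may oligomerise, and the acidic cerium stage may cause loss of acetal or silyl groups or over-oxidation of the very electron-rich naphthol. The fallback separates annulation from oxidation, sets out from 6 and 16 and returns at 19. The benzannulation is run with Ac2O and Et3N present (THF, 60 °C) so that the phenol is acetylated as it forms. Air and light then free the arene from chromium, and the bench-stable 2-[(S)-1-(tert-butyldimethylsilyloxy)-4-methylpent-3-enyl]-4-methoxy-5,8-bis(methoxymethoxy)naphthalen-1-yl acetate F1 is isolated. Methanolysis of the acetate (K2CO3, MeOH, argon) regenerates naphthol 18. After neutralisation and exchange into aqueous MeCN, 18 is oxidised at once with PhI(OAc)2 at 0 °C, a non-acidic hypervalent-iodine oxidative demethylation, to give 19.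

Step 9. Acetal transfer may be incomplete on the electron-poor ring, the silyl triflate may cause enolisation through C1′–H with erosion of configuration, or the TBS ether may be lost early. The fallback inverts the order and uses protic solvolysis, sets out from 19 and returns at 22. HF·pyridine in THF first removes the silyl ether to give 2-[(S)-1-hydroxy-4-methylpent-3-enyl]-5,8-bis(methoxymethoxy)naphthalene-1,4-dione F2, in which the alcohol sits on a non-tautomerising quinone. The two peri acetals, activated by the neighbouring carbonyls, are then cleaved with 2 M aq HCl in THF at 0 °C to rt for the shortest possible time, giving alkannin 22 directly.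

Step 5. The C5=C6 alkene may migrate into conjugation through enolisation of the CH2 group, or facial selectivity may be poor. The fallback builds the carbinol by allylation and then installs the trisubstituted alkene, sets out from 10 and returns at 15.
- Formylation of 10 (n-BuLi, THF, −78 °C; DMF; buffered quench) gives 3-(trimethylsilyl)propynal F3.
- Brown allylation with (−)-Ipc2B(allyl) in Et2O at −78 °C, the enantiomer expected to attack the Si face, gives (S)-1-(trimethylsilyl)hex-5-en-1-yn-3-ol F4.
- Silylation (TBSCl, imidazole, DMF) gives (S)-3-(tert-butyldimethylsilyloxy)-1-(trimethylsilyl)hex-5-en-1-yne F5.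
- Cross-metathesis with 2-methyl-2-butene (second-generation Grubbs catalyst RuCl2(=CHPh)(H2IMes)(PCy3), CH2Cl2, 40 °C) converts the vinyl group into the trisubstituted alkene of 15; the silyl-capped alkyne should stay inert.

Further compounds
F1 | step 8 | 2-[(S)-1-(tert-butyldimethylsilyloxy)-4-methylpent-3-enyl]-4-methoxy-5,8-bis(methoxymethoxy)naphthalen-1-yl acetate | CC(C)(C)[Si](C)(C)O[C@@H](CC=C(C)C)c1cc(OC)c2c(OCOC)ccc(OCOC)c2c1OC(C)=O
F2 | step 9 | 2-[(S)-1-hydroxy-4-methylpent-3-enyl]-5,8-bis(methoxymethoxy)naphthalene-1,4-dione | O[C@@H](CC=C(C)C)C1=CC(=O)c2c(OCOC)ccc(OCOC)c2C1=O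
F3 | step 5 | 3-(trimethylsilyl)propynal | C[Si](C)(C)C#CC=O
F4 | step 5 | (S)-1-(trimethylsilyl)hex-5-en-1-yn-3-ol | O[C@@H](CC=C)C#C[Si](C)(C)C
F5 | step 5 | (S)-3-(tert-butyldimethylsilyloxy)-1-(trimethylsilyl)hex-5-en-1-yne | CC(C)(C)[Si](C)(C)O[C@@H](CC=C)C#C[Si](C)(C)C
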